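**Assumption:** the target has no stereocentre and no stereogenic double bond, so it is achiral and no enantiocontrol is needed.

## Retrosynthetic overview

1. Target ⇒ aromatic Claisen rearrangement (last step) of the 5‑O‑(1,1‑dimethylallyl) ether of the 3‑aryl‑5‑hydroxy‑7‑methoxycoumarin; C6 is the only free ortho position of O5, so the prenyl position is fixed.
2. Ring C (pyranone) ⇒ intramolecular Knoevenagel condensation (C3=C4) of a 2‑formylaryl arylacetate.
3. Key bond C3–C1′ ⇒ electrophilic ester α‑carbon (rhodium carbenoid of the 2‑formylaryl diazoacetate, an enolonium equivalent) plus C4 of silylated resorcinol; both carbons are nucleophilic in their normal polarity.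
4. Diazoacetate ⇒ 2‑hydroxy‑4‑methoxy‑6‑(1,1‑dimethylallyloxy)benzaldehyde ⇒ symmetric 2,6‑dihydroxy‑4‑methoxybenzaldehyde ⇒ 2,4,6‑trimethoxybenzaldehyde.
5. Ring order: rings A and B are bought as benzenes; ring C is the only ring formed, directly after the key bond.

## Route

Step 1
Reactants: 1 2,4,6-trimethoxybenzaldehyde
Product: 2 2,6-dihydroxy-4-methoxybenzaldehyde
Conditions: AlCl3 (4 equiv), CH2Cl2, 0 °C to rt; ice/H2O
Reagents that add atoms: none
Why: Chelation-controlled Lewis acid demethylation: AlCl3 bound to the aldehyde oxygen cleaves only the two ortho methyl ethers through six-membered aluminium chelates, leaving the para OMe (future 7-OMe) intact.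

Step 2
Reactants: 3 2-methylbut-3-en-2-ol
Product: 5 methyl 2-methylbut-3-en-2-yl carbonate, via lithium alkoxide 4 (not isolated)
Conditions: n-BuLi, THF, −78 °C; then ClCO2Me, −78 °C to rt
Reagents that add atoms: methyl chloroformate COC(=O)Cl
Why: Acylation of a pre-formed tertiary alkoxide with a chloroformate (carbonate formation), needed because the tertiary alcohol is too hindered for amine-base acylation.

Step 3
Reactants: 2 2,6-dihydroxy-4-methoxybenzaldehyde; 5 methyl 2-methylbut-3-en-2-yl carbonate
Product: 6 2-hydroxy-4-methoxy-6-[(2-methylbut-3-en-2-yl)oxy]benzaldehyde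
Conditions: 5 (1.05 equiv), Pd(PPh3)4 (2 mol %), THF, 0 °C to rt
Reagents that add atoms: none
Why: Decarboxylative Tsuji–Trost O-allylation: zerovalent palladium ionises the carbonate, the released methoxide deprotonates one of the two equivalent phenols, and the phenoxide attacks the more substituted terminus of the 1,1-dimethylallyl palladium complex to give the reverse-prenyl ether; the second OH stays locked in its hydrogen bond to the aldehyde, so mono-etherification dominates.

Step 4
Reactants: 6 2-hydroxy-4-methoxy-6-[(2-methylbut-3-en-2-yl)oxy]benzaldehyde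
Product: 8 2-formyl-5-methoxy-3-[(2-methylbut-3-en-2-yl)oxy]phenyl 2-diazoacetate, via tosylhydrazone ester 7 (not isolated)
Conditions: TsNHN=CHCOCl (1.3 equiv), PhNMe2, CH2Cl2, 0 °C; then Et3N, 0 °C to rt
Reagents that add atoms: glyoxylic acid chloride p-toluenesulfonylhydrazone O=C(Cl)/C=N/NS(=O)(=O)c1ccc(C)cc1
Why: House diazoacetylation: O-acylation of the phenol by the acid chloride, then Et3N-induced loss of p-toluenesulfinate from the tosylhydrazone (Bamford–Stevens-type fragmentation) gives the aryl diazoacetate under conditions too mild to touch the aldehyde or the tertiary allyl ether.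

Step 5
Reactants: 8 2-formyl-5-methoxy-3-[(2-methylbut-3-en-2-yl)oxy]phenyl 2-diazoacetate; 9 1,3-bis(trimethylsilyloxy)benzene
Product: 12 3-(2,4-dihydroxyphenyl)-7-methoxy-5-[(2-methylbut-3-en-2-yl)oxy]-2H-chromen-2-one, via aryl arylacetate 10 (not isolated), via bis-silyl coumarin 11 (not isolated)
Conditions: 9 (5 equiv), Rh2(OAc)4 (1 mol %), CH2Cl2, rt, slow addition of 8; then DBU (1.5 equiv), rt; then K2CO3 (cat.), MeOH, rt; aq NH4Cl
Reagents that add atoms: none
Why: Proposed new method: the electrophilic rhodium carbenoid from 8 makes the ester α-carbon (future C3) an enolonium equivalent that is attacked by C4 of 9, its most nucleophilic position (para to one silyloxy group, ortho to the other), and rearomatisation gives 10 (closest known reaction type: rhodium-carbenoid aromatic substitution, that is formal C–H insertion, of alkoxyarenes by diazoacetates through a zwitterion or a donor–acceptor norcaradiene that reopens); DBU then closes ring C by intramolecular Knoevenagel aldol condensation as in the Perkin–Oglialoro coumarin synthesis, methanolysis removes the silyl groups, and no stereocentre is formed.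

Step 6
Reactants: 12 3-(2,4-dihydroxyphenyl)-7-methoxy-5-[(2-methylbut-3-en-2-yl)oxy]-2H-chromen-2-one
Product: 14 3-(2,4-dihydroxyphenyl)-5-hydroxy-7-methoxy-6-(3-methylbut-2-en-1-yl)-2H-chromen-2-one, via Claisen dienone 13 (not isolated)
Conditions: PhNEt2, 140 °C, Ar
Reagents that add atoms: none
Why: Aromatic Claisen rearrangement (3,3-sigmatropic shift) of the 1,1-dimethylallyl aryl ether delivers the allyl unit with allylic inversion to C6, the only free ortho position of O5, giving the linear 3-methylbut-2-enyl group; enolisation of the dienone restores the 5-phenol and erases its transient sp3 centre, so no stereocentre remains.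

## Compound list

1 | 2,4,6-trimethoxybenzaldehyde | COc1cc(OC)c(C=O)c(OC)c1 | starting material
2 | 2,6-dihydroxy-4-methoxybenzaldehyde | COc1cc(O)c(C=O)c(O)c1 | intermediate
3 | 2-methylbut-3-en-2-ol | CC(C)(O)C=C | starting material
4 | lithium 2-methylbut-3-en-2-olate (formed in the flask) | [Li+].[O-]C(C)(C)C=C | intermediate
5 | methyl 2-methylbut-3-en-2-yl carbonate | COC(=O)OC(C)(C)C=C | intermediate
6 | 2-hydroxy-4-methoxy-6-[(2-methylbut-3-en-2-yl)oxy]benzaldehyde | COc1cc(O)c(C=O)c(OC(C)(C)C=C)c1 | intermediate
7 | 2-formyl-5-methoxy-3-[(2-methylbut-3-en-2-yl)oxy]phenyl (2E)-2-[2-(4-methylbenzenesulfonyl)hydrazinylidene]acetate (formed in the flask) | COc1cc(OC(=O)/C=N/NS(=O)(=O)c2ccc(C)cc2)c(C=O)c(OC(C)(C)C=C)c1 | intermediate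
8 | 2-formyl-5-methoxy-3-[(2-methylbut-3-en-2-yl)oxy]phenyl 2-diazoacetate | COc1cc(OC(=O)C=[N+]=[N-])c(C=O)c(OC(C)(C)C=C)c1 | intermediate
9 | 1,3-bis(trimethylsilyloxy)benzene | C[Si](C)(C)Oc1cccc(O[Si](C)(C)C)c1 | starting material
10 | 2-formyl-5-methoxy-3-[(2-methylbut-3-en-2-yl)oxy]phenyl 2-[2,4-bis(trimethylsilyloxy)phenyl]acetate (formed in the flask) | COc1cc(OC(=O)Cc2ccc(O[Si](C)(C)C)cc2O[Si](C)(C)C)c(C=O)c(OC(C)(C)C=C)c1 | intermediate
11 | 3-[2,4-bis(trimethylsilyloxy)phenyl]-7-methoxy-5-[(2-methylbut-3-en-2-yl)oxy]-2H-chromen-2-one (formed in the flask) | COc1cc2oc(=O)c(-c3ccc(O[Si](C)(C)C)cc3O[Si](C)(C)C)cc2c(OC(C)(C)C=C)c1 | intermediate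
12 | 3-(2,4-dihydroxyphenyl)-7-methoxy-5-[(2-methylbut-3-en-2-yl)oxy]-2H-chromen-2-one | COc1cc2oc(=O)c(-c3ccc(O)cc3O)cc2c(OC(C)(C)C=C)c1 | intermediate
13 | 3-(2,4-dihydroxyphenyl)-7-methoxy-6-(3-methylbut-2-en-1-yl)-6H-chromene-2,5-dione (racemic at C6, formed in the flask) | COC1=CC2=C(C=C(c3ccc(O)cc3O)C(=O)O2)C(=O)C1CC=C(C)C | intermediate
14 | 3-(2,4-dihydroxyphenyl)-5-hydroxy-7-methoxy-6-(3-methylbut-2-en-1-yl)-2H-chromen-2-one | COc1cc2oc(=O)c(-c3ccc(O)cc3O)cc2c(O)c1CC=C(C)C | target

## Step count and risks

Total steps: 6. Longest linear sequence: 5 (steps 1, 3, 4, 5, 6); step 2 is a one-step branch and 9 is bought.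

**Most likely to fail, 1: step 5.** The acceptor-only carbenoid may choose the vinyl group, the neighbouring aldehyde oxygen or a silyl ether oxygen instead of the arene carbon. If the silyl groups fall off before ring closure, the 2′-phenol cleaves the tether to a benzofuranone.

**Most likely to fail, 2: step 3.** The ether may form as the linear prenyl isomer, or both phenols may react. The fallback sets out from 2 and returns at 6. Copper-catalysed propargylation (3-chloro-3-methylbut-1-yne, CuCl2·2H2O cat., DBU, MeCN, 0 °C) gives 2-hydroxy-4-methoxy-6-[(2-methylbut-3-yn-2-yl)oxy]benzaldehyde F1, in which the tertiary ether is fixed by the reagent. Semihydrogenation (H2, Pd on CaCO3 poisoned with Pb(OAc)2, quinoline, EtOAc) then gives 6.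

**Most likely to fail, 3: step 4.** The bulky hydrazone acid chloride may acylate the hydrogen-bonded phenol only sluggishly. The fallback sets out from 6 and returns at 8. Bromoacetyl bromide with pyridine in CH2Cl2 at 0 °C gives 2-formyl-5-methoxy-3-[(2-methylbut-3-en-2-yl)oxy]phenyl 2-bromoacetate F2. Brief treatment with N,N′-ditosylhydrazine and DBU in THF at 0 °C converts the bromoacetate into the diazoacetate 8.

## Further compounds

F1 | step 3 | 2-hydroxy-4-methoxy-6-[(2-methylbut-3-yn-2-yl)oxy]benzaldehyde | COc1cc(O)c(C=O)c(OC(C)(C)C#C)c1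
F2 | step 4 | 2-formyl-5-methoxy-3-[(2-methylbut-3-en-2-yl)oxy]phenyl 2-bromoacetate | COc1cc(OC(=O)CBr)c(C=O)c(OC(C)(C)C=C)c1
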